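**Assumption:** Dunnianol has no stereocentres and its biaryl axes rotate freely, so it is achiral; "single enantiomer" needs no stereocontrol.

## Retrosynthetic overview

1. Dunnianol ⇐ its tris(methyl ether) by global O-demethylation as the last step.
2. The three para-allyl groups ⇐ three aryl C–Cl bonds by one triple Stille allylation, so the alkenes never see halogenation or the biaryl coupling.
3. The m-terphenyl ⇐ 2,6-dibromo-4-chloroanisole + 2 × 5-chloro-2-methoxyphenylboronic acid by double Suzuki coupling (C–Br reacts, C–Cl is kept).
4. No rings are formed: all three arenes are bought preformed and both biaryl bonds are made in one operation.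

## Route

**Step 1**
Reactants: **1** 2,6-dibromo-4-chlorophenol; **2** iodomethane
Product: **3** 2,6-dibromo-4-chloroanisole (1,3-dibromo-5-chloro-2-methoxybenzene)
Conditions: MeI (1.5 equiv), K2CO3 (2 equiv), acetone, reflux
Reagents that add atoms: iodomethane, CI
Why: Williamson O-methylation of an acidic, readily deprotonated 2,6-dihalophenol; the aryl halides are inert to these conditions.

**Step 2**
Reactants: **3** 2,6-dibromo-4-chloroanisole (1 equiv); **4** 5-chloro-2-methoxyphenylboronic acid (2.6–3 equiv)
Product: **5** 5,5',5''-trichloro-2,2',2''-trimethoxy-1,1':3',1''-terphenyl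
Conditions: Pd(PPh3)4 (5 mol%), 2 M aq Na2CO3, DME, 85 °C
Reagents that add atoms: 5-chloro-2-methoxyphenylboronic acid, COc1ccc(Cl)cc1B(O)O
Why: Double Suzuki–Miyaura coupling; Pd/PPh3 inserts into the two C–Br bonds but not into the electron-rich C–Cl bonds, and each new biaryl bond is only di-ortho-substituted.

**Step 3**
Reactants: **5** trichloro-trimethoxy-terphenyl (1 equiv); **6** allyltributylstannane (4 equiv)
Product: **7** 5,5',5''-triallyl-2,2',2''-trimethoxy-1,1':3',1''-terphenyl
Conditions: Pd2(dba)3 (5 mol%), P(t-Bu)3 (20 mol%), CsF (7 equiv), dioxane, 100 °C; aq KF work-up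
Reagents that add atoms: allyltributylstannane, C=CC[Sn](CCCC)(CCCC)CCCC
Why: Triple Stille allylation; Pd/P(t-Bu)3 with fluoride activation of tin is a catalyst system built for electron-rich aryl chlorides of the 4-chloroanisole type, and the methyl ethers are inert.

**Step 4**
Reactants: **7** triallyl-trimethoxy-terphenyl
Product: **8** dunnianol (5,5',5''-triallyl-[1,1':3',1''-terphenyl]-2,2',2''-triol)
Conditions: BBr3 (4.5 equiv, 1 M in CH2Cl2), CH2Cl2, −78 → 0 °C; cold aq NaHCO3 quench
Reagents that add atoms: none
Why: Lewis-acid aryl methyl ether cleavage; at low temperature with a cold quench the terminal allyl groups should survive.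

## Compound list

1 | 2,6-dibromo-4-chlorophenol | Oc1c(Br)cc(Cl)cc1Br | starting material
2 | iodomethane | CI | starting material
3 | 2,6-dibromo-4-chloroanisole | COc1c(Br)cc(Cl)cc1Br | intermediate
4 | 5-chloro-2-methoxyphenylboronic acid | COc1ccc(Cl)cc1B(O)O | starting material
5 | 5,5',5''-trichloro-2,2',2''-trimethoxy-1,1':3',1''-terphenyl | COc1ccc(Cl)cc1-c1cc(Cl)cc(-c2cc(Cl)ccc2OC)c1OC | intermediate
6 | allyltributylstannane | C=CC[Sn](CCCC)(CCCC)CCCC | starting material
7 | 5,5',5''-triallyl-2,2',2''-trimethoxy-1,1':3',1''-terphenyl | C=CCc1ccc(OC)c(-c2cc(CC=C)cc(-c3cc(CC=C)ccc3OC)c2OC)c1 | intermediate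
8 | dunnianol | C=CCc1ccc(O)c(-c2cc(CC=C)cc(-c3cc(CC=C)ccc3O)c2O)c1 | target

## Summary

**Total steps:** 4
**Longest linear sequence:** 4 (compounds 4 and 6 are purchased)

**Steps most likely to fail, with fallbacks:**

1. **Step 3 (triple allylation).** Risks are incomplete tri-coupling, allyl-to-propenyl isomerisation, and Heck reaction of product alkenes with remaining C–Cl bonds. Fallback: reverse the polarity by triple Miyaura borylation of **5** (Pd/XPhos, B2pin2) to the tris-Bpin terphenyl, then Pd-catalysed coupling with allyl bromide at lower temperature.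
2. **Step 2 (double Suzuki).** Risks are stalling at mono-coupling and protodeboronation of the ortho-methoxy boronic acid. Fallback: replace the boron partner with an arylzinc made by directed ortho-lithiation of 4-chloroanisole (n-BuLi/TMEDA, then ZnCl2) and run a double Negishi coupling with **3**.
3. **Step 4 (demethylation beside three allyl groups).** Risks are HBr addition to the alkenes, isomerisation, and partial demethylation. Fallback: reorder the route by demethylating at the alkene-free stage **5** (BBr3), reprotecting as the tris-MOM ether, doing the allylation, and finishing with mild acid (HCl/MeOH) MOM removal.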